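Its constants are assumed; what happens was integrated by code.

I began from a ratio: dormant form over substrate stands at 21 at equilibrium, so I asked what would have to be true for much of this flask's substrate to become product.

    2 reagent in the reaction phase → homo dimer (k1 = 160 M⁻¹ s⁻¹)
    substrate + reagent in the reaction phase → product (k2 = 240 M⁻¹ s⁻¹)
    reagent in the reaction phase → decomposed reagent (k3 = 0.052 s⁻¹)
    reagent in the reaction phase ⇌ reagent in the second phase, rate k4*([reagent in the reaction phase] - [reagent in the second phase]/K4) per volume of the first phase (K4 = 0.68, k4 = 0.98 s⁻¹)
    substrate ⇌ dormant form (K5 = 21, k5 = 4.4 s⁻¹)

substrate 0.0020 M; reagent in the second phase 2.60 mM; time 6.0 s; volume of the second phase over the first 1.0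

- product at 6.0 s, in percent of the substrate charged
- the change that raises the amount of product at 6.0 s, in percent of the substrate charged most ("none" if none brings more than 2 percentage points) (south-west / east / none)
- amount of product at 6.0 s, in percent of the substrate charged, after east

- south-west: doubling the transfer coefficient of step 4, all else as stated
- east: doubling the amount of reagent in the second phase, all else as stated

Substrate was charged in the smaller amount, so I balanced it: substrate, dormant form (its resting state) and product sum to the charge. The exchange relaxes with a half-life of 0.150 s, much shorter than the run. I therefore treated substrate and dormant form as one pool, reacting through the pool constant k_p = 10.9 M⁻¹ s⁻¹, the product-step constant times the free share of the pool. Let E, the exposure, be the reagent concentration in the reaction phase summed over time. The pool then converts by the fraction 1 − exp(−k_p E), and half of the charge would need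

E = ln 2 / k_p = 0.0635 M·s

To see what the flask offers, I let the reagent partition at once to b = 1.55 mM, since the partition time 0.413 s is shorter than the time T = 3.39 s for loss to homo dimer. I dropped decomposition, whose half-life of 13 s is longer than T. That gave

E = b T ln(1 + t/T) = 5.35 mM·s

This is 11.9 times below the need, so I committed to y = 5.67%. Doubling the reagent in the second phase (east) gives E = 7.94 mM·s and yb = 8.30%. South-west, doubling the transfer coefficient of step 4, halves the partition time, and I reckoned the time saved, at b and k_p, as a gain of 0.349% of the charge. My choice was east.

The forecast said 7%, east and 11%, on “a small early burst and then a slow trickle”.

The flask gave 7.10%, and 11.4% after east, a gain of 4.3 percentage points against 1.1 points for south-west, so the choice is east. In that flask 2.47% of product already stood at 0.600 s. From 3.00 s to 6.0 s, k_p with the mean of the two reagent readings and the pool then present gives 2.1 points, and the flask rose 1.9 points. Neither k_p nor E holds the substrate charge, so my reckoning for the neighbour with 0.0080 M of substrate is the same number as for this flask, and at 6.00 s that neighbour gave 6.51%.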